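**Retrosynthetic overview**
1. Target 30 ⇐ nine-membered dienol 24 with a C8=C19 methylene. In the ring C1–C9 the C1 carbinol sits next to C9, and C9's neighbour C8 carries the one-carbon branch C19; this is the homoallylic-alcohol pattern left by a gamma-substituted allyl metal adding to an aldehyde. C19 oxygenation, oxidation of C18/C19 and equilibration of C8 follow the ring closure.
2. 24 ⇐ bromo aldehyde 22 by intramolecular Nozaki–Hiyama allylation (C1–C9 bond); this forms the only ring and sets C1 and C9 together.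
3. 22 ⇐ dienoate 18 ⇐ Stille coupling (C7–C8) of the (E)-alpha-iodoenoate 7 (C10 cis to C19) with the (Z)-alkenylstannane 17 (C5 cis to tin).
4. 7 ⇐ (S)-citronellal 1 with all ten carbons kept (alkyne, ynoate, syn hydrostannation); 17 ⇐ but-3-yn-1-ol 8 (methylalumination sets E C3=C4) and prop-2-yn-1-ol 14 (trans hydrostannation sets C6=C7).

Key step: step 16

Locants used throughout: ring carbons C1 (acetoxy carbon) to C9 (side-chain carbon); C18 is the carbon on C7, C19 the carbon on C8, C10 the side-chain methine.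
Assumption: the dialdehyde with the C8 formyl group trans to the C9 side chain (the target) is the more stable C8 epimer, so the closing equilibration converges on it.

**Step 1**
Reactants: 1 (S)-citronellal
Product: 3 (3S)-3,7-dimethyloct-6-en-1-yne, via enol nonaflate 2 (not isolated)
Conditions: NfF (C4F9SO2F, 1.2 equiv), phosphazene base P2-Et (2.5 equiv), DMF, −20 °C → rt
Reagents that add atoms: none
Why: O-sulfonylation of the aldehyde enolate gives the 1-alkenyl nonaflate, which loses nonaflate by base-induced elimination in the same flask (one-pot aldehyde-to-terminal-alkyne conversion), so all ten carbons are kept (C1 and C2 of citronellal become C8 and C9) and the non-acidic propargylic C10 stereocentre is untouched.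

**Step 2**
Reactants: 3 (3S)-3,7-dimethyloct-6-en-1-yne
Product: 5 ethyl (4S)-4,8-dimethylnon-7-en-2-ynoate, via lithium acetylide 4 (not isolated)
Conditions: n-BuLi, THF, −78 °C; ClCO2Et, −78 → 0 °C
Reagents that add atoms: ethyl chloroformate, CCOC(=O)Cl
Why: Deprotonation of the terminal alkyne and C-acylation of the acetylide with a chloroformate is the standard alkynoate synthesis and installs C19.

**Step 3**
Reactants: 5 ethyl (4S)-4,8-dimethylnon-7-en-2-ynoate
Product: 6 ethyl (2E,4S)-4,8-dimethyl-2-(tributylstannyl)nona-2,7-dienoate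
Conditions: Bu3SnH, Pd(PPh3)4 (2 mol %), THF, 0 °C → rt
Reagents that add atoms: tributyltin hydride, CCCC[SnH](CCCC)CCCC
Why: Palladium-catalysed hydrostannation of an alkynoate is a syn addition that puts tin on the alpha carbon (C8) and hydrogen on C9, which fixes C10 cis to the ester carbon C19.

**Step 4**
Reactants: 6 ethyl (2E,4S)-4,8-dimethyl-2-(tributylstannyl)nona-2,7-dienoate
Product: 7 ethyl (2E,4S)-2-iodo-4,8-dimethylnona-2,7-dienoate
Conditions: I2 (1.05 equiv), CH2Cl2, 0 °C
Reagents that add atoms: iodine, II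
Why: Iododestannylation occurs with retention at the sp2 carbon and is much faster than addition of iodine to the remote trisubstituted alkene.

**Step 5**
Reactants: 8 but-3-yn-1-ol
Product: 9 1-[(but-3-yn-1-yloxy)methyl]-4-methoxybenzene
Conditions: NaH, 4-methoxybenzyl chloride, Bu4NI (cat.), THF/DMF, 0 °C → rt
Reagents that add atoms: 4-methoxybenzyl chloride, COc1ccc(CCl)cc1
Why: Williamson etherification of the primary alkoxide gives the one protecting group that is later removed oxidatively, beside a silyl ether and an allylic bromide.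

**Step 6**
Reactants: 9 1-[(but-3-yn-1-yloxy)methyl]-4-methoxybenzene
Product: 12 (E)-5-[(4-methoxybenzyl)oxy]-3-methylpent-2-en-1-ol, via alkenylalane 10 (not isolated), via lithium alanate 11 (not isolated)
Conditions: Me3Al (2.5 equiv), Cp2ZrCl2 (0.25 equiv), CH2Cl2, 0 °C → rt; n-BuLi, hexane, 0 °C; (CH2O)n, THF, rt
Reagents that add atoms: trimethylaluminium, C[Al](C)C; formaldehyde (from paraformaldehyde), C=O
Why: Negishi zirconium-catalysed methylalumination is a syn addition (methyl to C3, aluminium to C4) and the derived alanate is hydroxymethylated with retention, which gives the E trisubstituted C3=C4 alkene.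

**Step 7**
Reactants: 12 (E)-5-[(4-methoxybenzyl)oxy]-3-methylpent-2-en-1-ol
Product: 13 (E)-1-{[(5-bromo-3-methylpent-3-en-1-yl)oxy]methyl}-4-methoxybenzene
Conditions: CBr4, PPh3, CH2Cl2, 0 °C
Reagents that add atoms: carbon tetrabromide, BrC(Br)(Br)Br
Why: Appel bromination of a primary allylic alcohol proceeds by SN2 displacement of the alkoxyphosphonium ion without allylic transposition.

**Step 8**
Reactants: 13 (E)-1-{[(5-bromo-3-methylpent-3-en-1-yl)oxy]methyl}-4-methoxybenzene; 14 prop-2-yn-1-ol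
Product: 15 (E)-8-[(4-methoxybenzyl)oxy]-6-methyloct-5-en-2-yn-1-ol
Conditions: CuI (0.2 equiv), K2CO3, Bu4NI (cat.), DMF, rt
Reagents that add atoms: none
Why: Copper-catalysed coupling of a terminal alkyne with an allylic bromide (alkylation of the copper acetylide) takes place at the primary carbon of the 3,3-disubstituted allyl unit and gives the skipped enyne with C3=C4 intact.

**Step 9**
Reactants: 15 (E)-8-[(4-methoxybenzyl)oxy]-6-methyloct-5-en-2-yn-1-ol
Product: 16 (2Z,5E)-8-[(4-methoxybenzyl)oxy]-6-methyl-2-(tributylstannyl)octa-2,5-dien-1-ol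
Conditions: Bu3SnH, [Cp*RuCl]4 (1.5 mol %), CH2Cl2, rt
Reagents that add atoms: tributyltin hydride, CCCC[SnH](CCCC)CCCC
Why: Ruthenium-catalysed trans-hydrostannation of a propargylic alcohol places tin on the carbon next to the carbinol (C7), guided by hydrogen bonding of the free hydroxyl to the chloride on ruthenium, and adds H and Sn anti, so C5 ends up cis to tin as the ring alkene C6=C7 requires.

**Step 10**
Reactants: 16 (2Z,5E)-8-[(4-methoxybenzyl)oxy]-6-methyl-2-(tributylstannyl)octa-2,5-dien-1-ol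
Product: 17 tert-butyldimethylsilyl ether of 16
Conditions: TBSCl, imidazole, CH2Cl2, 0 °C → rt
Reagents that add atoms: tert-butyldimethylsilyl chloride, CC(C)(C)[Si](C)(C)Cl
Why: Routine silylation of the primary allylic alcohol, needed so that the C18 oxygen cannot lactonise onto the C19 ester after the coupling.

**Step 11**
Reactants: 7 ethyl (2E,4S)-2-iodo-4,8-dimethylnona-2,7-dienoate; 17 tert-butyldimethylsilyl ether of 16
Product: 18 ethyl (2Z,3E,6E)-3-{[(tert-butyldimethylsilyl)oxy]methyl}-2-[(2S)-2,6-dimethylhept-5-en-1-ylidene]-9-[(4-methoxybenzyl)oxy]-7-methylnona-3,6-dienoate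
Conditions: Pd(PPh3)4 (10 mol %), CuTC (copper thiophene-2-carboxylate, Cu(O2CC4H3S), 1.5 equiv), DMF, 0 °C → rt
Reagents that add atoms: none
Why: Stille coupling with a copper carboxylate as transmetalation promoter joins the two fully substituted sp2 carbons C7 and C8 with retention of both alkene geometries, the electron-poor iodoenoate undergoing fast oxidative addition.

**Step 12**
Reactants: 18 dienoate
Product: 19 (3E,6E,8Z,10S)-7-{[(tert-butyldimethylsilyl)oxy]methyl}-8-(hydroxymethyl)-1-[(4-methoxybenzyl)oxy]-3,10,14-trimethylpentadeca-3,6,8,13-tetraene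
Conditions: i-Bu2AlH (2.5 equiv), CH2Cl2, −78 °C
Reagents that add atoms: none
Why: i-Bu2AlH reduces the conjugated ester to the primary allylic alcohol (C19) at low temperature without touching the ethers or the alkenes.

**Step 13**
Reactants: 19 C19 allylic alcohol
Product: 20 (3E,6E,8Z,10S)-8-(bromomethyl)-7-{[(tert-butyldimethylsilyl)oxy]methyl}-1-[(4-methoxybenzyl)oxy]-3,10,14-trimethylpentadeca-3,6,8,13-tetraene
Conditions: CBr4, PPh3, 2,6-lutidine, CH2Cl2, −20 °C
Reagents that add atoms: carbon tetrabromide, BrC(Br)(Br)Br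
Why: Appel bromination converts the primary allylic alcohol into the bromide by SN2 displacement under buffered, non-acidic conditions that keep both ethers.

**Step 14**
Reactants: 20 allylic bromide
Product: 21 (3E,6E,8Z,10S)-8-(bromomethyl)-7-{[(tert-butyldimethylsilyl)oxy]methyl}-3,10,14-trimethylpentadeca-3,6,8,13-tetraen-1-ol
Conditions: DDQ (1.3 equiv), CH2Cl2/pH 7 buffer, 0 °C
Reagents that add atoms: none
Why: Oxidative cleavage of the 4-methoxybenzyl ether by DDQ is neutral and non-nucleophilic, so the allylic bromide and the silyl ether persist, and the diene, which has a Z terminus, cannot reach the s-cis geometry needed for cycloaddition with the quinone.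

**Step 15**
Reactants: 21 bromo alcohol
Product: 22 (3E,6E,8Z,10S)-8-(bromomethyl)-7-{[(tert-butyldimethylsilyl)oxy]methyl}-3,10,14-trimethylpentadeca-3,6,8,13-tetraenal
Conditions: Dess–Martin periodinane, NaHCO3, CH2Cl2, 0 °C; used at once
Reagents that add atoms: none
Why: Buffered Dess–Martin oxidation gives the beta,gamma-unsaturated aldehyde under non-basic conditions that do not move C3=C4 into conjugation.

**Step 16**
Reactants: 22 bromo aldehyde
Product: 24 (1R,3E,6E,9R)-7-{[(tert-butyldimethylsilyl)oxy]methyl}-3-methyl-8-methylidene-9-[(2S)-6-methylhept-5-en-2-yl]cyclonona-3,6-dien-1-ol, via allylchromium 23 (not isolated)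
Conditions: CrCl2 (8 equiv), THF, rt; 22 added by syringe pump over 10 h (final 0.003 M); aqueous work-up
Reagents that add atoms: none
Why: Two equivalents of divalent chromium reduce the C19 allylic bromide by successive single-electron transfers to the trivalent allylchromium 23, which is non-basic and aldehyde-selective and adds through its gamma carbon C9 to the chromium-bound C1 aldehyde in a closed six-membered (Zimmerman–Traxler-type) transition state, as in intermolecular Nozaki–Hiyama allylation and its macrocyclising variants. The nine-membered ring closes in the 9-exo-trig mode (C9 onto the carbonyl carbon C1, oxygen outside the ring), and slow addition at high dilution suppresses dimerisation. The step needs the syn C1/C9 relation, which comes from the Z allylchromium (C10 cis to the CH2Cr group) reacting in the chair with C10 axial and C2 equatorial; this geometry is the stable one because the bulky C7 alkenyl substituent on C8 would otherwise sit cis to C10. The absolute sense at C9, and with it the Si face of the C1 aldehyde, is set by the C10 stereocentre: its C–H eclipses the C8=C9 bond to relieve A(1,3) strain with the CH2Cr group, so C1 approaches anti to the C11 chain, past the methyl group. This bias is modest and ring strain may favour a boat, so the diastereomer ratio is the main uncertainty; a chiral oxazoline–sulfonamide ligand on chromium can reinforce the C1 face without changing the step.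

**Step 17**
Reactants: 24 nine-membered dienol
Product: 25 acetate of 24
Conditions: Ac2O, pyridine, DMAP (cat.), CH2Cl2, 0 °C → rt
Reagents that add atoms: acetic anhydride, CC(=O)OC(C)=O
Why: DMAP-catalysed acylation of the secondary C1 alcohol proceeds without affecting any stereocentre.

**Step 18**
Reactants: 25 acetate
Product: 27 (1R,3E,6E,8S,9R)-7-{[(tert-butyldimethylsilyl)oxy]methyl}-8-(hydroxymethyl)-3-methyl-9-[(2S)-6-methylhept-5-en-2-yl]cyclonona-3,6-dien-1-yl acetate, via alkylborane 26 (not isolated)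
Conditions: 9-BBN, THF, 0 °C → rt; NaBO3·4H2O, THF/H2O, rt
Reagents that add atoms: sodium perborate, [Na+].[O-]OB=O
Why: 9-BBN hydroborates the 1,1-disubstituted C8=C19 alkene far faster than the three trisubstituted alkenes and puts boron on C19; hydrogen is expected to reach C8 from the face opposite the C9 side chain (giving C19 cis to C10, the 8S epimer), and perborate oxidises the C–B bond with retention without cleaving the acetate.

**Step 19**
Reactants: 27 C19 alcohol (8S)
Product: 28 (1R,3E,6E,8S,9R)-7,8-bis(hydroxymethyl)-3-methyl-9-[(2S)-6-methylhept-5-en-2-yl]cyclonona-3,6-dien-1-yl acetate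
Conditions: HF·pyridine, pyridine, THF, 0 °C → rt
Reagents that add atoms: none
Why: Fluoride-induced cleavage of the primary silyl ether under buffered, weakly acidic conditions avoids acetate hydrolysis or migration.

**Step 20**
Reactants: 28 diol (8S)
Product: 29 (1R,3E,6E,8S,9R)-7,8-diformyl-3-methyl-9-[(2S)-6-methylhept-5-en-2-yl]cyclonona-3,6-dien-1-yl acetate
Conditions: (COCl)2, DMSO, CH2Cl2, −78 °C; i-Pr2NEt, −78 → −30 °C
Reagents that add atoms: none
Why: Swern oxidation activates both hydroxyls as alkoxysulfonium ions before either aldehyde is released, which avoids the lactol and lactone that stepwise oxidants give with a 1,4-diol.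

**Step 21**
Reactants: 29 dialdehyde (8S)
Product: 30 (1R,3E,6E,8R,9R)-7,8-diformyl-3-methyl-9-[(2S)-6-methylhept-5-en-2-yl]cyclonona-3,6-dien-1-yl acetate
Conditions: DBU (0.1 equiv), CH2Cl2, 0 °C → rt
Reagents that add atoms: none
Why: Reversible enolisation of the C19 aldehyde (C8–H is alpha to the formyl group and allylic) equilibrates C8 to the epimer with the formyl group trans to the C9 side chain, while C1, C9 and C10 carry no acidic hydrogen and stay fixed.

**Compound list**
1 | (S)-citronellal, (3S)-3,7-dimethyloct-6-enal | C[C@@H](CCC=C(C)C)CC=O | starting material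
2 | (3S)-3,7-dimethylocta-1,6-dien-1-yl nonafluorobutane-1-sulfonate (E/Z mixture at the enol double bond) | C[C@@H](CCC=C(C)C)C=COS(=O)(=O)C(F)(F)C(F)(F)C(F)(F)C(F)(F)F | intermediate
3 | (3S)-3,7-dimethyloct-6-en-1-yne | C[C@@H](CCC=C(C)C)C#C | intermediate
4 | lithium (3S)-3,7-dimethyloct-6-en-1-yn-1-ide | [Li]C#C[C@@H](C)CCC=C(C)C | intermediate
5 | ethyl (4S)-4,8-dimethylnon-7-en-2-ynoate | CCOC(=O)C#C[C@@H](C)CCC=C(C)C | intermediate
6 | ethyl (2E,4S)-4,8-dimethyl-2-(tributylstannyl)nona-2,7-dienoate | CCOC(=O)/C(=C\[C@@H](C)CCC=C(C)C)[Sn](CCCC)(CCCC)CCCC | intermediate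
7 | ethyl (2E,4S)-2-iodo-4,8-dimethylnona-2,7-dienoate | CCOC(=O)/C(I)=C\[C@@H](C)CCC=C(C)C | intermediate
8 | but-3-yn-1-ol | C#CCCO | starting material
9 | 1-[(but-3-yn-1-yloxy)methyl]-4-methoxybenzene | C#CCCOCc1ccc(OC)cc1 | intermediate
10 | (E)-[4-(4-methoxybenzyloxy)-2-methylbut-1-en-1-yl]dimethylalane | C[Al](C)/C=C(\C)CCOCc1ccc(OC)cc1 | intermediate
11 | lithium butyl[(E)-4-(4-methoxybenzyloxy)-2-methylbut-1-en-1-yl]dimethylalanate | [Li+].CCCC[Al-](C)(C)/C=C(\C)CCOCc1ccc(OC)cc1 | intermediate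
12 | (E)-5-[(4-methoxybenzyl)oxy]-3-methylpent-2-en-1-ol | OC/C=C(\C)CCOCc1ccc(OC)cc1 | intermediate
13 | (E)-1-{[(5-bromo-3-methylpent-3-en-1-yl)oxy]methyl}-4-methoxybenzene | BrC/C=C(\C)CCOCc1ccc(OC)cc1 | intermediate
14 | prop-2-yn-1-ol | C#CCO | starting material
15 | (E)-8-[(4-methoxybenzyl)oxy]-6-methyloct-5-en-2-yn-1-ol | OCC#CC/C=C(\C)CCOCc1ccc(OC)cc1 | intermediate
16 | (2Z,5E)-8-[(4-methoxybenzyl)oxy]-6-methyl-2-(tributylstannyl)octa-2,5-dien-1-ol | OC/C(=C/C/C=C(\C)CCOCc1ccc(OC)cc1)[Sn](CCCC)(CCCC)CCCC | intermediate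
17 | tert-butyldimethylsilyl ether of 16 | CC(C)(C)[Si](C)(C)OC/C(=C/C/C=C(\C)CCOCc1ccc(OC)cc1)[Sn](CCCC)(CCCC)CCCC | intermediate
18 | ethyl (2Z,3E,6E)-3-{[(tert-butyldimethylsilyl)oxy]methyl}-2-[(2S)-2,6-dimethylhept-5-en-1-ylidene]-9-[(4-methoxybenzyl)oxy]-7-methylnona-3,6-dienoate | CCOC(=O)/C(=C\[C@@H](C)CCC=C(C)C)/C(CO[Si](C)(C)C(C)(C)C)=C\C/C=C(\C)CCOCc1ccc(OC)cc1 | intermediate
19 | (3E,6E,8Z,10S)-7-{[(tert-butyldimethylsilyl)oxy]methyl}-8-(hydroxymethyl)-1-[(4-methoxybenzyl)oxy]-3,10,14-trimethylpentadeca-3,6,8,13-tetraene | OC/C(=C\[C@@H](C)CCC=C(C)C)/C(CO[Si](C)(C)C(C)(C)C)=C\C/C=C(\C)CCOCc1ccc(OC)cc1 | intermediate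
20 | (3E,6E,8Z,10S)-8-(bromomethyl)-7-{[(tert-butyldimethylsilyl)oxy]methyl}-1-[(4-methoxybenzyl)oxy]-3,10,14-trimethylpentadeca-3,6,8,13-tetraene | BrC/C(=C\[C@@H](C)CCC=C(C)C)/C(CO[Si](C)(C)C(C)(C)C)=C\C/C=C(\C)CCOCc1ccc(OC)cc1 | intermediate
21 | (3E,6E,8Z,10S)-8-(bromomethyl)-7-{[(tert-butyldimethylsilyl)oxy]methyl}-3,10,14-trimethylpentadeca-3,6,8,13-tetraen-1-ol | BrC/C(=C\[C@@H](C)CCC=C(C)C)/C(CO[Si](C)(C)C(C)(C)C)=C\C/C=C(\C)CCO | intermediate
22 | (3E,6E,8Z,10S)-8-(bromomethyl)-7-{[(tert-butyldimethylsilyl)oxy]methyl}-3,10,14-trimethylpentadeca-3,6,8,13-tetraenal | O=CC/C(C)=C/C/C=C(/CO[Si](C)(C)C(C)(C)C)\C(CBr)=C\[C@@H](C)CCC=C(C)C | intermediate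
23 | allylchromium dichloride derived from 22 (CrCl2 on C19, trivalent chromium, Z at C8=C9) | O=CC/C(C)=C/C/C=C(/CO[Si](C)(C)C(C)(C)C)\C(C[Cr](Cl)Cl)=C\[C@@H](C)CCC=C(C)C | intermediate
24 | (1R,3E,6E,9R)-7-{[(tert-butyldimethylsilyl)oxy]methyl}-3-methyl-8-methylidene-9-[(2S)-6-methylhept-5-en-2-yl]cyclonona-3,6-dien-1-ol | O[C@@H]1C/C(C)=C/C/C=C(/CO[Si](C)(C)C(C)(C)C)C(=C)[C@H]1[C@@H](C)CCC=C(C)C | intermediate
25 | acetate of 24 | CC(=O)O[C@@H]1C/C(C)=C/C/C=C(/CO[Si](C)(C)C(C)(C)C)C(=C)[C@H]1[C@@H](C)CCC=C(C)C | intermediate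
26 | B-alkyl-9-borabicyclo[3.3.1]nonane from 25 (boron on C19, C19 cis to C10) | CC(=O)O[C@@H]1C/C(C)=C/C/C=C(/CO[Si](C)(C)C(C)(C)C)[C@@H](CB2C3CCCC2CCC3)[C@H]1[C@@H](C)CCC=C(C)C | intermediate
27 | (1R,3E,6E,8S,9R)-7-{[(tert-butyldimethylsilyl)oxy]methyl}-8-(hydroxymethyl)-3-methyl-9-[(2S)-6-methylhept-5-en-2-yl]cyclonona-3,6-dien-1-yl acetate | CC(=O)O[C@@H]1C/C(C)=C/C/C=C(/CO[Si](C)(C)C(C)(C)C)[C@@H](CO)[C@H]1[C@@H](C)CCC=C(C)C | intermediate
28 | (1R,3E,6E,8S,9R)-7,8-bis(hydroxymethyl)-3-methyl-9-[(2S)-6-methylhept-5-en-2-yl]cyclonona-3,6-dien-1-yl acetate | CC(=O)O[C@@H]1C/C(C)=C/C/C=C(/CO)[C@@H](CO)[C@H]1[C@@H](C)CCC=C(C)C | intermediate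
29 | (1R,3E,6E,8S,9R)-7,8-diformyl-3-methyl-9-[(2S)-6-methylhept-5-en-2-yl]cyclonona-3,6-dien-1-yl acetate (C8 epimer of the target) | CC(=O)O[C@@H]1C/C(C)=C/C/C=C(/C=O)[C@@H](C=O)[C@H]1[C@@H](C)CCC=C(C)C | intermediate
30 | (1R,3E,6E,8R,9R)-7,8-diformyl-3-methyl-9-[(2S)-6-methylhept-5-en-2-yl]cyclonona-3,6-dien-1-yl acetate | CC(=O)O[C@@H]1C/C(C)=C/C/C=C(/C=O)[C@H](C=O)[C@H]1[C@@H](C)CCC=C(C)C | target

**Totals**
Total step count: 21. Longest linear sequence: 17 steps (steps 5–10, then 11–21); the branch from citronellal (steps 1–4) joins at step 11.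

**Steps most likely to fail**

Step 16 (ring closure). The strain of the forming nine-membered ring (E alkene C3=C4, Z alkene C6=C7) may force the closed transition state into a boat or into the chair with C2 axial, which would give the anti C1/C9 pair, and closure may be slower than intermolecular coupling. Fallback: from bromo alcohol 21, displacement of bromide with Bu3SnLi (2.2 equiv, THF, −78 °C) would give the allylstannane alcohol F1. Parikh–Doering oxidation (SO3·pyridine, DMSO, i-Pr2NEt, 0 °C) would give the stannyl aldehyde F2. BF3·OEt2 in CH2Cl2 at −78 °C under high dilution would then form the same C1–C9 bond through an open antiperiplanar SE2' transition state, which is syn-selective for either allyl geometry and free of the chair/boat question; this rejoins the route at dienol 24.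

Step 21 (C8 equilibration). The base may also remove a C5 hydrogen, which is doubly allylic and vinylogous to the C18 enal, and so move C6=C7; or the equilibrium may not lie far enough on the side of 30. Fallback: from alcohol 27, buffered Dess–Martin oxidation would give the C19 monoaldehyde F3, in which C18 is still silylated and no enal is present. Equilibration with DBU would give the 8R aldehyde F4, NaBH4 at −20 °C the 8R alcohol F5, and HF·pyridine the 8R diol F6. Swern oxidation with i-Pr2NEt kept below −40 °C would then give target 30 directly.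

Step 11 (fragment coupling). Transmetalation at the tin-bearing C7, flanked by the silyloxymethyl group and the cis C5 methylene, may be so slow that protodestannylation or homocoupling of 7 takes over. Fallback: from stannane 17, iododestannylation (I2, CH2Cl2, 0 °C) would give the alkenyl iodide F7. Iodine–lithium exchange (t-BuLi, Et2O, −78 °C) would give the alkenyllithium F8, and ZnCl2 the alkenylzinc chloride F9. Negishi coupling of F9 with iodoenoate 7 (Pd(PPh3)4, THF, rt) rejoins the route at dienoate 18.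

**Further compounds**
F1 | step 16 | (3E,6E,8Z,10S)-7-{[(tert-butyldimethylsilyl)oxy]methyl}-3,10,14-trimethyl-8-[(tributylstannyl)methyl]pentadeca-3,6,8,13-tetraen-1-ol | CCCC[Sn](CCCC)(CCCC)C/C(=C\[C@@H](C)CCC=C(C)C)/C(CO[Si](C)(C)C(C)(C)C)=C\C/C=C(\C)CCO
F2 | step 16 | (3E,6E,8Z,10S)-7-{[(tert-butyldimethylsilyl)oxy]methyl}-3,10,14-trimethyl-8-[(tributylstannyl)methyl]pentadeca-3,6,8,13-tetraenal | CCCC[Sn](CCCC)(CCCC)C/C(=C\[C@@H](C)CCC=C(C)C)/C(CO[Si](C)(C)C(C)(C)C)=C\C/C=C(\C)CC=O
F3 | step 21 | (1R,3E,6E,8S,9R)-7-{[(tert-butyldimethylsilyl)oxy]methyl}-8-formyl-3-methyl-9-[(2S)-6-methylhept-5-en-2-yl]cyclonona-3,6-dien-1-yl acetate | CC(=O)O[C@@H]1C/C(C)=C/C/C=C(/CO[Si](C)(C)C(C)(C)C)[C@@H](C=O)[C@H]1[C@@H](C)CCC=C(C)C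
F4 | step 21 | (1R,3E,6E,8R,9R)-7-{[(tert-butyldimethylsilyl)oxy]methyl}-8-formyl-3-methyl-9-[(2S)-6-methylhept-5-en-2-yl]cyclonona-3,6-dien-1-yl acetate | CC(=O)O[C@@H]1C/C(C)=C/C/C=C(/CO[Si](C)(C)C(C)(C)C)[C@H](C=O)[C@H]1[C@@H](C)CCC=C(C)C
F5 | step 21 | (1R,3E,6E,8R,9R)-7-{[(tert-butyldimethylsilyl)oxy]methyl}-8-(hydroxymethyl)-3-methyl-9-[(2S)-6-methylhept-5-en-2-yl]cyclonona-3,6-dien-1-yl acetate | CC(=O)O[C@@H]1C/C(C)=C/C/C=C(/CO[Si](C)(C)C(C)(C)C)[C@H](CO)[C@H]1[C@@H](C)CCC=C(C)C
F6 | step 21 | (1R,3E,6E,8R,9R)-7,8-bis(hydroxymethyl)-3-methyl-9-[(2S)-6-methylhept-5-en-2-yl]cyclonona-3,6-dien-1-yl acetate | CC(=O)O[C@@H]1C/C(C)=C/C/C=C(/CO)[C@H](CO)[C@H]1[C@@H](C)CCC=C(C)C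
F7 | step 11 | tert-butyl{[(2Z,5E)-2-iodo-8-[(4-methoxybenzyl)oxy]-6-methylocta-2,5-dien-1-yl]oxy}dimethylsilane | CC(C)(C)[Si](C)(C)OC/C(I)=C/C/C=C(\C)CCOCc1ccc(OC)cc1
F8 | step 11 | alkenyllithium from F7 (lithium on C7, geometry retained) | CC(C)(C)[Si](C)(C)OC/C([Li])=C/C/C=C(\C)CCOCc1ccc(OC)cc1
F9 | step 11 | alkenylzinc chloride from F8 (ZnCl on C7, geometry retained) | CC(C)(C)[Si](C)(C)OC/C([Zn]Cl)=C/C/C=C(\C)CCOCc1ccc(OC)cc1
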